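Your vessel is closed, stirred and held at constant volume and temperature, so watch one curve first: the logarithm of the fraction of starting material left, against time.

| flask | starting material | reagent | remark | time |
|---|---|---|---|---|
| south-east | 0.54 M | 0.80 M | run made earlier |  |
| teal | 0.80 M | 0.800 M |  | 20 min |
| blue | 0.80 M | 1.00 M |  | 20 min |
| ochre | 0.80 M | 1.50 M |  | 20 min |
| amber | 0.80 M | 2.50 M |  | 20 min |

- south-east (time / min: target / %, starting material / %): 1.00: 9.4, 85.3; 1.33: 10.8, 80.2; 2.00: 14.3, 72.0; 3.00: 17.9, 62.6; 5.00: 21.8, 46.9; 8.00: 23.3, 33.4; 12.0: 21.8, 20.3

(each reading ± 1 percentage point)

- percent here means starting material units held: one self-condensation product counts as two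
- what may be going on: starting material <-> other conformer; starting material + reagent -> target; reagent + other conformer -> isomer of the product A; 2 starting material -> self-condensation product; target <-> isomer of the product B
- "hardly changes" means that all values lie within two and a half points (for a concentration: within two and a half percent of the largest)

* amount of target at the end, in percent of the starting material charged for teal, blue, ochre, amber, in this order
* the shape of the row from first to last (falls, then rises / rises, then falls / rises all the way / falls all the way / hardly changes)

The south-east run reads 72.0% left at 2.00 min. That gives 0.164 min⁻¹ as the early loss constant, the natural logarithm of charged over left, divided by the time. Between 8.00 min and 12.0 min the same constant reads 0.124 min⁻¹, lower than the early reading, so it has kept 75.8% of its early value, a figure that carries the scatter of the readings behind it.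

Now take two extremes for teal. In the first, loss ignores the reagent: the constant holds, the decay is first-order, and teal ends with 3.74% left. In the second, loss is wholly second-order with the reagent. Teal's charges are equal and its reagent matches the south-east charge, so the fraction left is one over one plus the constant times the time, 23.3%.

A wholly second-order loss ties the constant to the reagent remaining, and at 8.00 min at least 55.0% of the south-east reagent charge remains. The constant kept more than that but less than all of it, so the south-east run lies between the extremes, and teal should too. Part of the loss answers to reagent, so expect the fraction of starting material left to fall along the row from teal to amber. That does not give the target row: in the south-east run, while starting material went on falling, the target read 21.8%, 23.3% and 21.8% at 5.00 min, 8.00 min and 12.0 min, so target is also being used. The end amount therefore depends on that drain and on any return from isomer of the product B as well as on the feed.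

The forecast gives 13.5%, 16%, 24% and 26%, a row that rises all the way, on the ground that “more reagent raises total target plus isomer B”.

The flask gives 17.5%, 20.0%, 23.5% and 25.5%: the row rises all the way.

    starting material ⇌ other conformer (K = 1.50, k = 0.0680 min⁻¹)
    starting material + reagent → target (k = 0.130 M⁻¹ min⁻¹)
    reagent + other conformer → isomer of the product A (k = 0.100 M⁻¹ min⁻¹)
    2 starting material → self-condensation product (k = 5.20 × 10⁻⁴ M⁻¹ min⁻¹)
    target ⇌ isomer of the product B (K = 2.60, k = 0.150 min⁻¹)

Teal holds 15.2% starting material at 20.0 min, inside its bracket . Amber holds 0.461%, and 0.164 min⁻¹ brackets that too: its first-order end is 3.74% and its second-order end, with reagent in excess, is 0.0632%. In teal, starting material goes to target 1.5 times as fast as it goes forward to other conformer at the start, and 0.53 times as fast at 20.0 min.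

(The readings are simulated for an exercise, noise included.)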